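## Retrosynthetic overview

1. Ring numbering follows 3,5-dimethylorsellinic acid. C1 bears CO2H, C2 the enol OH (O2), C3 a CH3, C4 the ketone (O4), C5 is the quaternary stereocentre (CH3 and farnesyl C1'), and C6 bears a CH3. This six-membered ring is the only ring.
2. Feature used: C5 lies para to O2, and O2 stands next to the C1 carboxyl, so O2 and the C1 C=O form a salicylate-type two-point binding site. The 2,4-dienone of the target is the enol tautomer of the 2,5-dienone that a para-Claisen shift from O2 would give.
3. Key disconnection C5–C1': the bond is made by walking the farnesyl group from O2 over C3 to C5 (Claisen, then Cope), not by alkylation. The walk runs on one face of the flat, achiral aryl farnesyl ether 10, held in a chiral Lewis acid chelate. This one isomerisation dearomatises the ring, sets C5, fixes the site (para only) and returns the linear 2'E chain.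
4. Ether 10 comes from 3-methylorsellinic acid 1 through a fluoride-labile ester, C5-methylation by formylation/hydrogenolysis, O4 silylation and O2 farnesylation. One fluoride step after the key step frees O4 and CO2H.
5. Ring order: no ring is closed. The benzene ring is bought and is turned into the cyclohexadienone in step 6.

Key step: step 6

Assumption 1: the sense of induction of the chiral Lewis acid on this new substrate cannot be predicted with certainty, so "the ligand" means the antipode that delivers (R)-C5; both antipodes are accessible from (S)- or (R)-pipecolic acid.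

Assumption 2: the O2-H/O4-H enol forms of the 1,3-diketone interconvert freely, so the free compound is written in the tautomer given for the target (O2-H hydrogen bonded to the carboxyl).

## Route

**Step 1**
Reactants: 1 2,4-dihydroxy-3,6-dimethylbenzoic acid (3-methylorsellinic acid); 2 2-(trimethylsilyl)ethanol
Product: 3 2-(trimethylsilyl)ethyl (TMSE) 2,4-dihydroxy-3,6-dimethylbenzoate
Conditions: PPh3, DIAD, THF, 0 °C → rt (1.0 equiv of 2)
Reagents that add atoms: none
Why: Mitsunobu esterification, in which the carboxylate (far more acidic than either phenol) is O-alkylated at the activated CH2 of 2, so the shielding of the 2,6-disubstituted carboxyl carbon does not matter and the free phenols stay untouched.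

**Step 2**
Reactants: 3 TMSE 2,4-dihydroxy-3,6-dimethylbenzoate
Product: 5 TMSE 5-formyl-2,4-dihydroxy-3,6-dimethylbenzoate, via C5 aryl-CH=NMe2(+) chloride (iminium salt) 4 (not isolated)
Conditions: POCl3, DMF, 0 → 40 °C; then H2O, 0 °C → rt
Reagents that add atoms: N,N-dimethylformamide, CN(C)C=O (formyl carbon); water, O (aldehyde oxygen)
Why: Vilsmeier–Haack formylation, in which C5 is the only unsubstituted ring carbon and is ortho to O4 and para to O2, so the electrophile can enter only there, and water hydrolyses iminium salt 4.

**Step 3**
Reactants: 5 TMSE 5-formyl-2,4-dihydroxy-3,6-dimethylbenzoate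
Product: 7 TMSE 2,4-dihydroxy-3,5,6-trimethylbenzoate (TMSE ester of 3,5-dimethylorsellinic acid), via 5-hydroxymethyl compound 6 (not isolated)
Conditions: H2 (3–4 atm), 10% Pd/C, AcOH–EtOAc, rt
Reagents that add atoms: none
Why: Catalytic hydrogenation followed by benzylic hydrogenolysis, in which the aldehyde is reduced to alcohol 6 and its C–O bond, activated by the ortho (O4) and para (O2) donors, is cleaved in the acidic medium while ester and silane are inert.

**Step 4**
Reactants: 7 TMSE 2,4-dihydroxy-3,5,6-trimethylbenzoate
Product: 8 TMSE 2-hydroxy-3,5,6-trimethyl-4-(triisopropylsilyloxy)benzoate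
Conditions: TIPSOTf (1.05 equiv), 2,6-lutidine, CH2Cl2, −78 → 0 °C
Reagents that add atoms: triisopropylsilyl triflate, CC(C)[Si](C(C)C)(C(C)C)OS(=O)(=O)C(F)(F)F
Why: Chemoselective O-silylation, in which O2-H is tied up in the hydrogen bond to the ester carbonyl and is much less nucleophilic, so one equivalent of silyl triflate should take O4-H only.

**Step 5**
Reactants: 8 TMSE 2-hydroxy-3,5,6-trimethyl-4-(triisopropylsilyloxy)benzoate; 9 (2E,6E)-farnesyl bromide
Product: 10 TMSE 2-[(2E,6E)-farnesyloxy]-3,5,6-trimethyl-4-(triisopropylsilyloxy)benzoate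
Conditions: Cs2CO3, DMF, 0 °C → rt
Reagents that add atoms: none
Why: Williamson ether synthesis (SN2 at the primary allylic bromide), in which the caesium phenoxide in a dipolar aprotic solvent should react at oxygen, the alkene geometries are untouched, and the TIPS ether flanked by two methyl groups should resist the base.

**Step 6**
Reactants: 10 TMSE 2-[(2E,6E)-farnesyloxy]-3,5,6-trimethyl-4-(triisopropylsilyloxy)benzoate
Product: 12 TMSE (5R)-5-[(2E,6E)-farnesyl]-3,5,6-trimethyl-2-oxo-4-(triisopropylsilyloxy)cyclohexa-3,6-diene-1-carboxylate (cross-conjugated 2,5-dienone; C3=C4 and C6=C1), via (3R)-ortho-dienone carrying at C3 the (3R)-3,7,11-trimethyldodeca-1,6,10-trien-3-yl group 11 (not isolated)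
Conditions: Co(OTf)2 (10 mol %), C2-symmetric bis(pipecolamide) N,N'-dioxide ligand (N-aryl = 2,6-diisopropylphenyl, 1,3-propanediyl linker, 11 mol %), 4 Å MS, ClCH2CH2Cl, 35 °C
Reagents that add atoms: none
Why: Proposed new method: the cationic Co(II)–N,N'-dioxide complex binds 10 through the ether oxygen O2 and the C1 ester carbonyl (six-membered chelate), polarises the O2–C1' bond and triggers a charge-accelerated aromatic Claisen shift to C3 (ortho-dienone 11) followed by a Cope shift C3→C5, i.e. a para-Claisen rearrangement, whose closest known reaction type is the chiral-Lewis-acid-catalysed para-Claisen rearrangement of 1-allyloxy-2-naphthoates, extended here to a monocyclic, fully substituted resorcylate and a γ,γ-disubstituted allyl group. No ring is closed; the purchased benzene ring is dearomatised to the cyclohexadienone of the target. The only lasting new stereocentre, C5, is controlled by the ligand, which shields one face of the chelated arene so that the out-of-plane O-farnesyl group sits on the open face, and since both shifts are suprafacial the face chosen at O2 is the face reached at C5 (R with the matching antipode). Two allylic inversions return the linear attachment through C1', and a chair Claisen followed by a chair Cope puts the C3' methyl cis to C1' again, so the 2'E geometry is returned stereospecifically, while a contact ion pair sliding over the same face would lead to the same product. The site selectivity needed (C5 against C3, C1 and O4) is secured by the substrate: both ortho carbons are blocked so the walk cannot stop there by rearomatisation, the O4-TIPS group keeps C4 as an enol ether, which makes C5 nucleophilic and closes the escape of the allyl group to O4, and only the O2 ether is activated by chelation. The driving force is the exchange of a crowded aryl ether for a C–C bond and a push–pull vinylogous ester/β-keto ester, which costs far less aromatic energy than a simple phenol, and thermal para-Claisen shifts need much higher temperature, so turnover should pass through the chiral complex only.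

**Step 7**
Reactants: 12 TMSE (5R)-5-farnesyl-3,5,6-trimethyl-2-oxo-4-(triisopropylsilyloxy)cyclohexa-3,6-diene-1-carboxylate
Product: 14 (5R)-5-[(2E,6E)-farnesyl]-2-hydroxy-3,5,6-trimethyl-4-oxocyclohexa-2,6-diene-1-carboxylic acid (target, CID137333727), via TMSE (5R)-5-farnesyl-2-hydroxy-3,5,6-trimethyl-4-oxocyclohexa-2,6-diene-1-carboxylate (enol ester) 13 (not isolated)
Conditions: TBAF (4 equiv), THF, 0 °C → rt, Ar; then cold 0.1 M HCl to pH 3–4, extraction below 10 °C
Reagents that add atoms: none
Why: Fluoride-induced desilylation, in which the vinylogous silyl ester at O4 falls first to give 13, and attack of fluoride on the SiMe3 group then expels ethene and the carboxylate (β-elimination) without any attack at the hindered, deactivated carbonyl carbon; C5 is quaternary and cannot epimerise, and the freed 1,3-diketone enol settles in the tautomer of the target.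

## Compound list

| No. | Name | SMILES | Role |
|---|---|---|---|
| 1 | 2,4-dihydroxy-3,6-dimethylbenzoic acid | Cc1cc(O)c(C)c(O)c1C(=O)O | starting material |
| 2 | 2-(trimethylsilyl)ethanol | C[Si](C)(C)CCO | starting material |
| 3 | TMSE 2,4-dihydroxy-3,6-dimethylbenzoate | Cc1cc(O)c(C)c(O)c1C(=O)OCC[Si](C)(C)C | intermediate |
| 4 | C5 iminium chloride (not isolated) | Cc1c(C=[N+](C)C)c(O)c(C)c(O)c1C(=O)OCC[Si](C)(C)C.[Cl-] | intermediate |
| 5 | TMSE 5-formyl-2,4-dihydroxy-3,6-dimethylbenzoate | Cc1c(C=O)c(O)c(C)c(O)c1C(=O)OCC[Si](C)(C)C | intermediate |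
| 6 | TMSE 2,4-dihydroxy-5-(hydroxymethyl)-3,6-dimethylbenzoate (not isolated) | Cc1c(CO)c(O)c(C)c(O)c1C(=O)OCC[Si](C)(C)C | intermediate |
| 7 | TMSE 2,4-dihydroxy-3,5,6-trimethylbenzoate | Cc1c(C)c(O)c(C)c(O)c1C(=O)OCC[Si](C)(C)C | intermediate |
| 8 | TMSE 2-hydroxy-3,5,6-trimethyl-4-(triisopropylsilyloxy)benzoate | Cc1c(C)c(O[Si](C(C)C)(C(C)C)C(C)C)c(C)c(O)c1C(=O)OCC[Si](C)(C)C | intermediate |
| 9 | (2E,6E)-farnesyl bromide | CC(C)=CCC/C(C)=C/CC/C(C)=C/CBr | starting material |
| 10 | TMSE 2-[(2E,6E)-farnesyloxy]-3,5,6-trimethyl-4-(triisopropylsilyloxy)benzoate | CC(C)=CCC/C(C)=C/CC/C(C)=C/COc1c(C)c(O[Si](C(C)C)(C(C)C)C(C)C)c(C)c(C)c1C(=O)OCC[Si](C)(C)C | intermediate |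
| 11 | (3R,3'R)-ortho-dienone with the tertiary allyl group on C3 (not isolated) | C=C[C@@](C)(CC/C=C(\C)CCC=C(C)C)[C@@]1(C)C(=O)C(C(=O)OCC[Si](C)(C)C)=C(C)C(C)=C1O[Si](C(C)C)(C(C)C)C(C)C | intermediate |
| 12 | (5R)-2,5-dienone, O4-TIPS, TMSE ester | CC(C)=CCC/C(C)=C/CC/C(C)=C/C[C@@]1(C)C(O[Si](C(C)C)(C(C)C)C(C)C)=C(C)C(=O)C(C(=O)OCC[Si](C)(C)C)=C1C | intermediate |
| 13 | (5R)-enol TMSE ester (not isolated) | CC(C)=CCC/C(C)=C/CC/C(C)=C/C[C@@]1(C)C(=O)C(C)=C(O)C(C(=O)OCC[Si](C)(C)C)=C1C | intermediate |
| 14 | (5R)-5-farnesyl-2-hydroxy-3,5,6-trimethyl-4-oxocyclohexa-2,6-diene-1-carboxylic acid | CC(C)=CCC/C(C)=C/CC/C(C)=C/C[C@@]1(C)C(=O)C(C)=C(O)C(C(=O)O)=C1C | target |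

Total step count: 7. Longest linear sequence: 7 (from 1).

## Steps most likely to fail

**Step 6 (labelled step).**
- What may go wrong: full ionisation of the O2–C1' bond may outrun the ordered shift. This could cause direct collapse of the allyl cation at C3, loss of the farnesyl unit by elimination or cyclisation, poor facial discrimination, or catalyst inhibition by the chelating product.
- Fallback (known chemistry): it sets out from 7 and 9 and comes back at 13.
- Compound 7 is deprotonated twice with LiHMDS (toluene–THF, −20 → 0 °C) and C-alkylated at C5 with 9. This is an intermolecular alkylative dearomatisation, the reaction type established for polysubstituted resorcylates and acylphloroglucinols with allylic bromides.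
- After chromatographic removal of isomers it gives the racemic enol TMSE ester F1.
- The enantiomers are separated by preparative SFC on a polysaccharide chiral phase into 13 and the (5S)-enol TMSE ester F2, which is set aside. The configuration is assigned by ECD.
- Compound 13 is then treated under the conditions of step 7.

**Step 7.**
- What may go wrong: the liberated β-keto-acid-type enol may lose CO2 under the basic fluoride conditions or on acidification. The β-elimination may also stall once the ring is an electron-rich enolate.
- Fallback: it sets out from 10 and comes back at 14. Both silicon-labile groups are exchanged at the robust aromatic stage, so the end game becomes a non-basic Si–O cleavage.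
- TBAF (THF, rt) converts 10 into 2-[(2E,6E)-farnesyloxy]-4-hydroxy-3,5,6-trimethylbenzoic acid F3.
- TIPSCl and imidazole (DMF, rt) then give triisopropylsilyl 2-farnesyloxy-3,5,6-trimethyl-4-(triisopropylsilyloxy)benzoate F4.
- The conditions of step 6 carry F4 through the (3R,3'R)-ortho-dienone TIPS ester F5 (not isolated) to the (5R)-2,5-dienone bis-TIPS compound F6.
- HF·pyridine buffered with pyridine (THF, 0 °C) cleaves the silyl ester and the vinylogous silyl ester to give 14.

**Step 5.**
- What may go wrong: the ambident phenoxide may be alkylated at carbon. Intermolecular silyl transfer from O4 to the O2 phenoxide may also occur, followed by farnesylation at the wrong oxygen.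
- Fallback: it sets out from 8 and comes back at 10. The activation is reversed, so the phenol stays neutral and the allylic alcohol is activated.
- This is a Mitsunobu etherification of 8 with commercial (2E,6E)-farnesol (CC(C)=CCC/C(C)=C/CC/C(C)=C/CO), PPh3 and DIAD in toluene at 0 °C → rt at high concentration. No base and no free phenoxide are present.
- This fallback makes no compound outside the list (F0).

## Further compounds

F1 | step 6 | racemic TMSE 5-farnesyl-2-hydroxy-3,5,6-trimethyl-4-oxocyclohexa-2,6-diene-1-carboxylate | CC(C)=CCC/C(C)=C/CC/C(C)=C/CC1(C)C(=O)C(C)=C(O)C(C(=O)OCC[Si](C)(C)C)=C1C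
F2 | step 6 | (5S)-enol TMSE ester (enantiomer of 13) | CC(C)=CCC/C(C)=C/CC/C(C)=C/C[C@]1(C)C(=O)C(C)=C(O)C(C(=O)OCC[Si](C)(C)C)=C1C
F3 | step 7 | 2-[(2E,6E)-farnesyloxy]-4-hydroxy-3,5,6-trimethylbenzoic acid | CC(C)=CCC/C(C)=C/CC/C(C)=C/COc1c(C)c(O)c(C)c(C)c1C(=O)O
F4 | step 7 | triisopropylsilyl 2-[(2E,6E)-farnesyloxy]-3,5,6-trimethyl-4-(triisopropylsilyloxy)benzoate | CC(C)=CCC/C(C)=C/CC/C(C)=C/COc1c(C)c(O[Si](C(C)C)(C(C)C)C(C)C)c(C)c(C)c1C(=O)O[Si](C(C)C)(C(C)C)C(C)C
F5 | step 7 | (3R,3'R)-ortho-dienone TIPS ester (not isolated) | C=C[C@@](C)(CC/C=C(\C)CCC=C(C)C)[C@@]1(C)C(=O)C(C(=O)O[Si](C(C)C)(C(C)C)C(C)C)=C(C)C(C)=C1O[Si](C(C)C)(C(C)C)C(C)C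
F6 | step 7 | (5R)-2,5-dienone, O4-TIPS, TIPS ester | CC(C)=CCC/C(C)=C/CC/C(C)=C/C[C@@]1(C)C(O[Si](C(C)C)(C(C)C)C(C)C)=C(C)C(=O)C(C(=O)O[Si](C(C)C)(C(C)C)C(C)C)=C1C
F0 | step 5 | none | none
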